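Start with the split.

| flask | starting material | first nucleophile | second nucleophile | remark | time |
|---|---|---|---|---|---|
| amber | 1.3 M | 1.32 M | 0.84 M | run made earlier |  |
| dusk | 0.40 M | 1.32 M | 0.600 M |  | 2.5 min |
| winter | 1.2 M | 1.32 M | 0.840 M |  | 2.5 min |
| spring | 0.30 M | 1.32 M | 0.200 M |  | 2.5 min |
| summer | 1.2 M | 0.300 M | 2.50 M |  | 2.5 min |
| autumn | 0.30 M | 1.32 M | 0.840 M |  | 2.5 min |

- amber (time / s: target / %, starting material / %): 10.0: 3.9, 83.4; 25.0: 12.6, 63.9; 40.0: 19.5, 49.8; 60.0: 26.6, 36.1; 90.0: 33.0, 23.2

(readings scatter by 0.5 percentage points)

- the numbers in the tables scatter with a standard deviation of 0.5 percentage points
- a reading or a percentage of target counts all its forms, free or not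

* all flasks from highest to lowest amount of target, in percent of the starting material charged, at 2.5 min (dusk / winter / spring / summer / autumn)
* the amount of target, in percent of the starting material charged of the flask you put first, at 2.5 min
* the amount of target, in percent of the starting material charged of the flask you put last, at 2.5 min

In amber, target lags: after 10.0 s it reads 3.9%, while 16.6% of the starting material has gone. So I take something to stand between them, an intermediate for which the two nucleophiles compete, as two monomers compete for a chain end. Amber's late decay reads 0.0147 /s; held constant and taken for each flask, that leaves 11.0% of the starting material at 2.5 min by my estimate. That gives two extreme flasks. If first nucleophile catches the intermediate each time, target equals the conversion, 89.0%. If second nucleophile does, target stays at zero.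

I place the real flasks between these, at the share of the conversion that goes to target. Between its last two readings, amber reads 0.496 of target gained per starting material lost. Take that share over its remainder and divide by the charged ratio of first to second nucleophile. This is the capture ratio, a selectivity factor read at charged concentrations: 0.627. Multiply it by a flask's charged ratio to get x, and the share is x/(1+x).

My reckoning gives spring a share of 0.805, so 71.6% of target. Dusk gets 51.6%, and summer 0.0699, so 6.22%. Autumn and winter share amber's ratio and tie at 44.1%. But amber's early decay, 0.0182 /s, is faster than the late one, which points to a loss of higher order in starting material. That loss should cost winter at 1.2 M more than autumn at 0.30 M, so I put autumn ahead.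

The forecast says autumn > dusk > winter > spring > summer, with 43% first and 18% last, on “a steady yield of about 0.47 per starting material consumed”. We part there, since my share moves with the ratio.

The flask gives spring > dusk > autumn > winter > summer, with spring at 64.8% and summer at 6.90%.

    first nucleophile + intermediate → target (k = 0.0640 /M/s)
    starting material → intermediate (k = 0.0140 /s)
    first nucleophile → decomposed reagent (k = 0.00800 /s)
    second nucleophile + intermediate → other capture product (k = 0.0490 /M/s)
    crystals ⇌ target, rate k5*(cs5 - [target]) while solid is left; crystals form when [target] > cs5 (solubility = 13.0 mM, k = 0.420 /s)
    2 starting material → homo dimer (k = 0.00180 /M/s)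

At 2.50 min spring holds 12.8% of other capture product, so 0.835 of its two captured products is target. The neighbour of summer charged with 1.2 M of first nucleophile gets a share of 0.231 from the capture ratio 0.627, so 20.6% of target by my estimate, and at 2.5 min that flask holds 21.9%.

The readings are simulated for an exercise; the scatter is artificial.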